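The vessel is closed and stirred, Z above the solution is held, and no L is dissolved at the start, so L has to come in from the gas.

- zeta: E 1.5 M; Z 200 mM (held); J 7.2 mM; run made earlier
- flask: E 0.76 M; Z 200 mM (held); J 7.2 mM; time 15 min

zeta run (percent of the E charged): time / min: G / % = 0.417: 1.4; 1.00: 3.3; 2.00: 5.1; 3.00: 8.3; 5.00: 11.4

(standard deviation of a reading: 0.5 percentage points)

- at the start none of L is dissolved
- the numbers in the tables scatter by 0.5 percentage points (one standard deviation)
- steps that have been proposed: E + L -> D; Z <-> L; 2 J -> X; G <-> Q; E + L + J -> J + G

1. amount of G at 15 min, in percent of the E charged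
2. concentration of L in solution at 15 min, in percent of saturation

On logarithmic axes the zeta readings climb with slope 0.844, close to one. The zeta curve is therefore nearly straight and can be carried forward in two ways. Kept as percent per minute, it gives 34.2% of G in the flask at the asked time.

Kept as amount, it gives the delivery, the concentration of G made per minute, read from the last zeta point as 34.2 mM min⁻¹. Spread over the smaller charge of the flask, that is 67.5%. The two ways part by 1.97, the ratio of the E charges.

To find which one cheats, turn the percent way into amount: the flask must then take up 17.3 mM min⁻¹, less than the zeta run's 34.2 mM min⁻¹, under the same Z, although the step Z <-> L holds no E. The percent way suits L near saturation in both runs; the delivery suits L far below saturation in both, with the uptake alike under the same Z.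

The step 2 J -> X is proposed, and a rate leaning on J falls as J goes, so a line this straight looks more like a steady supply of L from the gas. The reckoning made here therefore takes the delivery: G somewhat under 67.5%, with Q and D possibly taking a part, and L well below saturation.

The forecast differs, with 23% of G and L at 97%, on the ground “If the rate is first order in E”.

The flask gives 56.8% of G, with L at 39.6% of saturation.

    E + L → D (k = 0.00200 L mol⁻¹ s⁻¹)
    Z ⇌ L, rate k2*(csat - [L]) (kL = 0.00430 s⁻¹)
    2 J → X (k = 0.350 L mol⁻¹ s⁻¹)
    G ⇌ Q (K = 0.210, k = 0.0110 s⁻¹)
    E + L + J → J + G (k = 17.0 L² mol⁻² s⁻¹)

In the flask at the asked time, G, Q and D together stand at 72.0% of the E charged, an average of 36.5 mM min⁻¹ against the delivery of 34.2 mM min⁻¹. For the same flask read at 4.0 min, the delivery gives 18.0% of G, and that flask holds 18.4%.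

The data were computed for an exercise; noise was put on by code.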